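**Retrosynthetic overview**

- Numbering: ring A (five-membered) is C1(Me, quaternary)–C2–C3–C4(iPr)=C5; ring B (seven-membered) is C5–C6–C7–C8(CH2O–vanillate)=C9–C10–C1. The plan rests on the tetrasubstituted C4=C5 alkene, which both rings share and which sits next to quaternary C1: its two carbons are treated as the carbonyl carbons of a 1,5-diketone.
- Disconnections: ester C–O (Mitsunobu, last) to allylic alcohol 16; C4=C5 (intramolecular McMurry coupling) to diketone 14; C1–C2 (chiral-imine Michael addition, sets the only stereocentre) to racemic cycloheptenone 9; ring B by rhodium-catalysed [5+2] cycloaddition of vinylcyclopropane 5 with alkyne 7.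
- Ring order: ring B first (step 4), ring A last (step 7).

Key step: step 7

Assumption: the enamine of the seven-membered ketone is taken to show the same facial preference as that of 2-methylcyclohexanone (hence the (R)-amine), and the alkyne in step 4 is taken to insert with its substituted carbon away from the vinyl terminus.

**Step 1**
Reactants: 1 (1-ethoxycyclopropoxy)trimethylsilane; 2 isopropenylmagnesium bromide (solution in THF)
Product: 4 1-(prop-1-en-2-yl)cyclopropan-1-ol, via 1-ethoxycyclopropan-1-ol 3 (not isolated)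
Conditions: MeOH, rt, concentrate; then 2 (2.5 equiv), THF, 0 °C to reflux; sat. aq. NH4Cl
Reagents that add atoms: none
Why: Methanolysis frees the cyclopropanone hemiketal, whose magnesium alkoxide collapses to cyclopropanone in the flask and is trapped by a second equivalent of the alkenyl Grignard reagent (Grignard addition to a masked cyclopropanone); the neutral quench avoids acid-induced ring expansion.

**Step 2**
Reactants: 4 1-(prop-1-en-2-yl)cyclopropan-1-ol
Product: 5 tert-butyldimethyl{[1-(prop-1-en-2-yl)cyclopropyl]oxy}silane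
Conditions: TBSCl, imidazole, DMF, rt
Reagents that add atoms: tert-butyldimethylsilyl chloride, CC(C)(C)[Si](C)(C)Cl
Why: Silylation of the cyclopropanol under basic conditions should give the 1-siloxy vinylcyclopropane needed as the five-carbon partner without opening the strained ring.

**Step 3**
Reactants: 6 propargyl alcohol
Product: 7 tert-butyl(diphenyl)(prop-2-yn-1-yloxy)silane
Conditions: TBDPSCl, imidazole, CH2Cl2, 0 °C to rt
Reagents that add atoms: tert-butyldiphenylsilyl chloride, CC(C)(C)[Si](Cl)(c1ccccc1)c1ccccc1
Why: Standard silylation of a primary alcohol; TBDPS is chosen over TBS so that this ether outlasts the acidic enol-ether and imine hydrolyses of steps 4 and 6.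

**Step 4**
Reactants: 5 tert-butyldimethyl{[1-(prop-1-en-2-yl)cyclopropyl]oxy}silane; 7 tert-butyl(diphenyl)(prop-2-yn-1-yloxy)silane
Product: 9 rac-5-{[tert-butyl(diphenyl)silyl]oxymethyl}-2-methylcyclohept-4-en-1-one, via silyl enol ether cycloadduct 8 (not isolated)
Conditions: [Rh(CO)2Cl]2 (2.5 mol %), ClCH2CH2Cl, 80 °C; then 1% aq. HCl in EtOH, rt, short contact
Reagents that add atoms: none
Why: Rhodium-catalysed [5+2] cycloaddition of a vinylcyclopropane with an alkyne: cyclopropane cleavage gives a rhoda-allyl metallacycle, the alkyne should insert with its CH terminus bonding to the vinyl CH2 so that the bulky silyloxymethyl carbon stays distal and is joined last to the cyclopropane CH2, and brief acid then hydrolyses the TBS enol ether 8 while the TBDPS ether persists; C2 forms racemic, which is harmless because step 6 passes through the planar enamine.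

**Step 5**
Reactants: 9 rac-5-{[tert-butyl(diphenyl)silyl]oxymethyl}-2-methylcyclohept-4-en-1-one; 10 (R)-1-phenylethylamine
Product: 11 N-[(1R)-1-phenylethyl]-5-{[tert-butyl(diphenyl)silyl]oxymethyl}-2-methylcyclohept-4-en-1-imine (mixture of C2 epimers and C=N isomers, used crude)
Conditions: TsOH·H2O (cat.), toluene, reflux, Dean–Stark
Reagents that add atoms: none
Why: Acid-catalysed imine condensation driven by azeotropic removal of water; the C2 epimers interconvert through the secondary enamine, so the mixture is of no consequence.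

**Step 6**
Reactants: 11 the imine of step 5; 12 4-methylpent-1-en-3-one
Product: 14 (2R)-5-{[tert-butyl(diphenyl)silyl]oxymethyl}-2-methyl-2-(4-methyl-3-oxopentyl)cyclohept-4-en-1-one, via Michael adduct imine 13 (not isolated)
Conditions: 12 (1.3 equiv, freshly distilled), THF, rt to 40 °C, several days; then 10% aq. AcOH, rt
Reagents that add atoms: water, O
Why: Michael-type alkylation of a chiral imine through its more substituted secondary enamine tautomer (aza-ene-like, with N–H transfer to the enone α-carbon), which erases the C2 configuration of 9 and sets the quaternary centre by addition to the enamine face anti to the phenyl group of the auxiliary; by analogy with the imine of 2-methylcyclohexanone the (R)-amine should give the (R)-diketone, and mild aqueous acid then releases 14 and the amine.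

**Step 7**
Reactants: 14 (2R)-5-{[tert-butyl(diphenyl)silyl]oxymethyl}-2-methyl-2-(4-methyl-3-oxopentyl)cyclohept-4-en-1-one
Product: 15 tert-butyl{[(8aR)-8a-methyl-3-(propan-2-yl)-1,2,4,5,8,8a-hexahydroazulen-6-yl]methoxy}diphenylsilane
Conditions: TiCl3(DME)1.5 (ca. 10 equiv), Zn–Cu couple, DME, reflux 3 h; then 14 in DME by syringe pump over ca. 30 h at reflux, further reflux; filtration through Florisil
Reagents that add atoms: none
Why: Intramolecular McMurry coupling: low-valent titanium transfers one electron to each ketone, the two titanium-bound ketyls at C4 and C5 combine to a titanium pinacolate, and this is deoxygenated on the metal in refluxing DME to the C4=C5 alkene. The closest known reaction type is the titanium-induced cyclisation of 1,5-diketones to tetrasubstituted cyclopentenes. Ring A closes as a five-membered ring by ketyl–ketyl coupling of two carbonyls held 1,5 by the C1–C2–C3 tether, a mode favoured over intermolecular coupling by slow addition at high dilution. No stereocentre is created, and C1, being quaternary, keeps the configuration set in step 6. The step needs positional and chemoselectivity: only the two former carbonyl carbons are joined and no cation or enolate is involved, so the alkene cannot appear elsewhere, the C8=C9 alkene and the TBDPS ether are not reduced, and keeping the diketone concentration low in an excess of pre-formed reagent should outpace Lewis-acid aldol condensation.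

**Step 8**
Reactants: 15 tert-butyl{[(8aR)-8a-methyl-3-(propan-2-yl)-1,2,4,5,8,8a-hexahydroazulen-6-yl]methoxy}diphenylsilane
Product: 16 [(8aR)-8a-methyl-3-(propan-2-yl)-1,2,4,5,8,8a-hexahydroazulen-6-yl]methanol
Conditions: TBAF, THF, 0 °C to rt
Reagents that add atoms: none
Why: Fluoride-induced cleavage of the silyl ether, driven by the Si–F bond; the diene and the quaternary centre are inert.

**Step 9**
Reactants: 16 [(8aR)-8a-methyl-3-(propan-2-yl)-1,2,4,5,8,8a-hexahydroazulen-6-yl]methanol; 17 vanillic acid
Product: 18 [(8aR)-8a-methyl-3-(propan-2-yl)-1,2,4,5,8,8a-hexahydroazulen-6-yl]methyl 4-hydroxy-3-methoxybenzoate (target)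
Conditions: PPh3, DIAD, THF, 0 °C to rt (17 in slight excess)
Reagents that add atoms: none
Why: Mitsunobu esterification, in which the carboxylic acid, far more acidic than the phenol, is the pronucleophile that displaces the alkoxyphosphonium at the primary allylic carbon (SN2), so the phenol needs no protection and no stereocentre is touched.

**Compound list**

1 | (1-ethoxycyclopropoxy)trimethylsilane | CCOC1(O[Si](C)(C)C)CC1 | starting material
2 | isopropenylmagnesium bromide | CC(=C)[Mg]Br | starting material
3 | 1-ethoxycyclopropan-1-ol | CCOC1(O)CC1 | intermediate (not isolated)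
4 | 1-(prop-1-en-2-yl)cyclopropan-1-ol | CC(=C)C1(O)CC1 | intermediate
5 | tert-butyldimethyl{[1-(prop-1-en-2-yl)cyclopropyl]oxy}silane | CC(=C)C1(O[Si](C)(C)C(C)(C)C)CC1 | intermediate
6 | propargyl alcohol | C#CCO | starting material
7 | tert-butyl(diphenyl)(prop-2-yn-1-yloxy)silane | C#CCO[Si](c1ccccc1)(c1ccccc1)C(C)(C)C | intermediate
8 | tert-butyl({5-[(tert-butyldiphenylsilyl)oxymethyl]-2-methylcyclohepta-1,4-dien-1-yl}oxy)dimethylsilane | CC1=C(O[Si](C)(C)C(C)(C)C)CCC(CO[Si](c2ccccc2)(c2ccccc2)C(C)(C)C)=CC1 | intermediate (not isolated)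
9 | rac-5-{[tert-butyl(diphenyl)silyl]oxymethyl}-2-methylcyclohept-4-en-1-one | CC1CC=C(CO[Si](c2ccccc2)(c2ccccc2)C(C)(C)C)CCC1=O | intermediate
10 | (R)-1-phenylethylamine | C[C@@H](N)c1ccccc1 | starting material
11 | N-[(1R)-1-phenylethyl]-5-{[tert-butyl(diphenyl)silyl]oxymethyl}-2-methylcyclohept-4-en-1-imine (C2 epimers) | CC1CC=C(CO[Si](c2ccccc2)(c2ccccc2)C(C)(C)C)CCC1=N[C@H](C)c1ccccc1 | intermediate
12 | 4-methylpent-1-en-3-one | CC(C)C(=O)C=C | starting material
13 | (2R)-N-[(1R)-1-phenylethyl] imine of diketone 14 at the ring carbonyl | CC(C)C(=O)CC[C@]1(C)CC=C(CO[Si](c2ccccc2)(c2ccccc2)C(C)(C)C)CCC1=N[C@H](C)c1ccccc1 | intermediate (not isolated)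
14 | (2R)-5-{[tert-butyl(diphenyl)silyl]oxymethyl}-2-methyl-2-(4-methyl-3-oxopentyl)cyclohept-4-en-1-one | CC(C)C(=O)CC[C@]1(C)CC=C(CO[Si](c2ccccc2)(c2ccccc2)C(C)(C)C)CCC1=O | intermediate
15 | tert-butyl{[(8aR)-8a-methyl-3-(propan-2-yl)-1,2,4,5,8,8a-hexahydroazulen-6-yl]methoxy}diphenylsilane | CC(C)C1=C2CCC(CO[Si](c3ccccc3)(c3ccccc3)C(C)(C)C)=CC[C@@]2(C)CC1 | intermediate
16 | [(8aR)-8a-methyl-3-(propan-2-yl)-1,2,4,5,8,8a-hexahydroazulen-6-yl]methanol | CC(C)C1=C2CCC(CO)=CC[C@@]2(C)CC1 | intermediate
17 | vanillic acid | COc1cc(C(=O)O)ccc1O | starting material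
18 | [(8aR)-8a-methyl-3-(propan-2-yl)-1,2,4,5,8,8a-hexahydroazulen-6-yl]methyl 4-hydroxy-3-methoxybenzoate | COc1cc(C(=O)OCC2=CC[C@@]3(C)CCC(C(C)C)=C3CC2)ccc1O | target

**Step count**

Total steps: 9. Longest linear sequence: 8 steps (1, 2, 4, 5, 6, 7, 8, 9).

**Steps most likely to fail**

1. Step 7. The coupling may stall at the titanium pinacolate, because the diol is ditertiary and flanked by the quaternary carbon, or aldol condensation of the 1,5-diketone may compete with ketyl formation. The fallback sets out from 14 and returns at 15. Compound 14 would be cyclised with SmI2 (THF, t-BuOH, −78 °C to rt; ketyl–ketyl pinacol coupling forming the same C4–C5 bond) to the ring A cis-diol F1. F1 would be converted with thiophosgene and DMAP (CH2Cl2, 0 °C to rt) into the cyclic thionocarbonate F2. F2 would be heated with 1,3-dimethyl-2-phenyl-1,3,2-diazaphospholidine (THF, 40 °C; Corey–Winter olefination, syn-elimination from the cis-diol) to give 15.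

2. Step 4. Regioselectivity of alkyne insertion may erode, placing the silyloxymethyl group at C4 of the cycloheptenone, and the siloxy vinylcyclopropane may be lost by premature desilylation. The fallback sets out from 1 and returns at 9; it builds the ring by ring-closing metathesis, where the substituent positions are fixed by connectivity.
   - 2-Bromoprop-2-en-1-ol would be silylated (TBDPSCl, imidazole) to [(2-bromoprop-2-en-1-yl)oxy](tert-butyl)diphenylsilane F3.
   - Compound 1 with ZnCl2 (Et2O) would give the zinc homoenolate bis(3-ethoxy-3-oxopropyl)zinc F4, which would be coupled with F3 (PdCl2[P(o-tolyl)3]2, THF; Negishi coupling) to ethyl 4-{[tert-butyl(diphenyl)silyl]oxymethyl}pent-4-enoate F5.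
   - F5 would be converted (MeNH(OMe)·HCl, i-PrMgCl, THF, −20 °C) into the Weinreb amide F6, and F6 with isopropenylmagnesium bromide 2 would give the dienone 6-{[tert-butyl(diphenyl)silyl]oxymethyl}-2-methylhepta-1,6-dien-3-one F7.
   - Copper-catalysed conjugate addition of vinylmagnesium bromide (CuBr·SMe2, TMSCl, THF, −78 °C, then aqueous work-up) would give 2-{[tert-butyl(diphenyl)silyl]oxymethyl}-6-methylnona-1,8-dien-5-one F8.
   - Ring-closing metathesis of F8 (second-generation Grubbs catalyst, CH2Cl2, 40 °C, high dilution) would close ring B to 9.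

3. Step 6. Addition of the seven-membered-ring enamine to the hindered vinyl ketone may be slow or poorly face-selective, and the vinyl ketone may polymerise over the long reaction time. The fallback sets out from 8 (isolated by omitting the acid treatment of step 4) and returns at 14.
   - Compound 8 would be cleaved with MeLi (THF, 0 °C to rt) to the regiodefined lithium enolate and trapped with allyl chloroformate (−78 °C) as the allyl enol carbonate F9.
   - Decarboxylative asymmetric allylic alkylation of F9 (Pd2(dba)3, (S)-t-BuPHOX, THF, rt; Tsuji-type) should give the (2R)-2-allyl-2-methyl ketone F10; the ligand is chosen by analogy with 2-methylcyclohexanone, with the descriptor reversed for CIP reasons only.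
   - Aldehyde-selective Wacker oxidation of the terminal alkene (PdCl2(PhCN)2, CuCl2·2H2O, AgNO2, O2, t-BuOH/MeNO2) would give the keto aldehyde F11.
   - i-PrMgBr (THF, −78 °C) should add to the aldehyde in preference to the hindered ring ketone, giving the hydroxy ketone F12, and Dess–Martin periodinane would oxidise F12 to 14.

**Further compounds**

F1 | step 7 | (8aR)-6-{[tert-butyl(diphenyl)silyl]oxymethyl}-8a-methyl-3-(propan-2-yl)-1,2,3,3a,4,5,8,8a-octahydroazulene-3,3a-diol (cis-diol, carbinol centres not assigned) | CC(C)C1(O)CC[C@]2(C)CC=C(CO[Si](c3ccccc3)(c3ccccc3)C(C)(C)C)CCC12O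
F2 | step 7 | cyclic thionocarbonate of F1 | CC(C)C12CC[C@]3(C)CC=C(CO[Si](c4ccccc4)(c4ccccc4)C(C)(C)C)CCC13OC(=S)O2
F3 | step 4 | [(2-bromoprop-2-en-1-yl)oxy](tert-butyl)diphenylsilane | C=C(Br)CO[Si](c1ccccc1)(c1ccccc1)C(C)(C)C
F4 | step 4 | bis(3-ethoxy-3-oxopropyl)zinc | CCOC(=O)CC[Zn]CCC(=O)OCC
F5 | step 4 | ethyl 4-{[tert-butyl(diphenyl)silyl]oxymethyl}pent-4-enoate | CCOC(=O)CCC(=C)CO[Si](c1ccccc1)(c1ccccc1)C(C)(C)C
F6 | step 4 | 4-{[tert-butyl(diphenyl)silyl]oxymethyl}-N-methoxy-N-methylpent-4-enamide | CON(C)C(=O)CCC(=C)CO[Si](c1ccccc1)(c1ccccc1)C(C)(C)C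
F7 | step 4 | 6-{[tert-butyl(diphenyl)silyl]oxymethyl}-2-methylhepta-1,6-dien-3-one | CC(=C)C(=O)CCC(=C)CO[Si](c1ccccc1)(c1ccccc1)C(C)(C)C
F8 | step 4 | 2-{[tert-butyl(diphenyl)silyl]oxymethyl}-6-methylnona-1,8-dien-5-one (racemic) | C=CCC(C)C(=O)CCC(=C)CO[Si](c1ccccc1)(c1ccccc1)C(C)(C)C
F9 | step 6 | allyl 5-{[tert-butyl(diphenyl)silyl]oxymethyl}-2-methylcyclohepta-1,4-dien-1-yl carbonate | C=CCOC(=O)OC1=C(C)CC=C(CO[Si](c2ccccc2)(c2ccccc2)C(C)(C)C)CC1
F10 | step 6 | (2R)-5-{[tert-butyl(diphenyl)silyl]oxymethyl}-2-methyl-2-(prop-2-en-1-yl)cyclohept-4-en-1-one | C=CC[C@]1(C)CC=C(CO[Si](c2ccccc2)(c2ccccc2)C(C)(C)C)CCC1=O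
F11 | step 6 | 3-[(1R)-4-{[tert-butyl(diphenyl)silyl]oxymethyl}-1-methyl-7-oxocyclohept-3-en-1-yl]propanal | O=CCC[C@]1(C)CC=C(CO[Si](c2ccccc2)(c2ccccc2)C(C)(C)C)CCC1=O
F12 | step 6 | (2R)-5-{[tert-butyl(diphenyl)silyl]oxymethyl}-2-(3-hydroxy-4-methylpentyl)-2-methylcyclohept-4-en-1-one (carbinol epimers) | CC(C)C(O)CC[C@]1(C)CC=C(CO[Si](c2ccccc2)(c2ccccc2)C(C)(C)C)CCC1=O
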